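Quinone ring B (C1=O, C2–OAr, C3–OMe, C4=O, C5 and C6 prenylated) is cut at C3–C4 and C5=C6. The contiguous atoms C6–C1–C2–C3 are the four carbons of a squarate-derived cyclobutenone in which the para pair C3/C6 is still σ-bonded. C4–C5 is an α-ethoxyalkenyllithium. In one operation, 1,2-addition (C3–C4), oxyanion-driven 4π opening of C3–C6, 6π closure (C5–C6) and loss of silanol should give the hexasubstituted arene with every substituent placed. The hindered diaryl ether is made earlier as a simple squarate ester. O-methylation, ceric oxidation and desilylation finish the synthesis.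

Key step: step 7

Remark on the chemistry: the ring B numbering above is used throughout. The target has no stereocentre. The cyclobutenone and the cascade intermediates are racemic or diastereomer mixtures, and their stereocentres vanish on aromatisation.

Step 1
Reactants: 1 methyl 2,4,6-trihydroxybenzoate
Product: 2 methyl 2-hydroxy-4,6-bis(triisopropylsilyloxy)benzoate
Conditions: i-Pr3SiOTf (2.05 equiv), 2,6-lutidine, CH2Cl2, −78 → 0 °C
Reagents that add atoms: triisopropylsilyl triflate, CC(C)[Si](OS(=O)(=O)C(F)(F)F)(C(C)C)C(C)C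
Why: Silyl ether formation: the para hydroxyl and one of the two equivalent ortho hydroxyls react, and the last hydroxyl should stay free because it is hydrogen-bonded to the ester carbonyl and crowded.

Step 2
Reactants: 3 squaric acid
Product: 4 3,4-dichlorocyclobut-3-ene-1,2-dione
Conditions: (COCl)2, DMF (cat.), CH2Cl2, reflux
Reagents that add atoms: oxalyl chloride, O=C(Cl)C(=O)Cl
Why: Vilsmeier-type chlorodehydroxylation of a vinylogous carboxylic acid, the standard access to squaric acid dichloride.

Step 3
Reactants: 4 3,4-dichlorocyclobut-3-ene-1,2-dione, 2 methyl 2-hydroxy-4,6-bis(triisopropylsilyloxy)benzoate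
Product: 6 methyl 2-[(2-methoxy-3,4-dioxocyclobut-1-en-1-yl)oxy]-4,6-bis(triisopropylsilyloxy)benzoate, via chloro aryl squarate 5 (not isolated)
Conditions: 2, i-Pr2NEt, CH2Cl2, −78 → −30 °C; then MeOH (1.0 equiv), i-Pr2NEt, −30 → 0 °C
Reagents that add atoms: methanol, CO
Why: Two addition–elimination reactions on a vinylogous acid chloride: the aryloxy donor slows the second substitution enough to stop at 5, and chloride remains a much better leaving group than aryloxide when one equivalent of methanol follows.

Step 4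
Reactants: 6 aryl methyl squarate (product of step 3), 7 1-chloro-3-methylbut-2-ene (prenyl chloride)
Product: 10 (±)-methyl 2-{[2-methoxy-3-(3-methylbut-2-enyl)-4-oxo-3-(trimethylsilyloxy)cyclobut-1-en-1-yl]oxy}-4,6-bis(triisopropylsilyloxy)benzoate, via prenylbarium chloride 8 (not isolated), via barium alkoxide 9 (not isolated)
Conditions: BaI2, Li, biphenyl, THF, rt (activated barium metal); 7, −78 °C; 6, −78 °C; then Me3SiCl, −78 → 0 °C
Reagents that add atoms: chlorotrimethylsilane, C[Si](C)(C)Cl
Why: α-Selective allylbarium 1,2-addition: allylbarium reagents couple at the unsubstituted terminus without allylic transposition, attack should go to the carbonyl next to C–OMe (vinylogous to the weak, bulky aryloxy donor, so the more electrophilic and less hindered one), and the new stereocentre is racemic and is destroyed in step 7.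

Step 5
Reactants: 11 ethoxyacetylene, 12 1-bromo-3-methylbut-2-ene (prenyl bromide)
Product: 14 1-ethoxy-5-methylhex-4-en-1-yne, via lithium ethoxyacetylide 13 (not isolated)
Conditions: n-BuLi, THF, −78 °C; 12, DMPU, −78 °C → rt
Reagents that add atoms: none
Why: SN2 alkylation of a lithium alkoxyacetylide at the unhindered CH2 of a primary allylic bromide, helped by the dipolar cosolvent.

Step 6
Reactants: 14 1-ethoxy-5-methylhex-4-en-1-yne
Product: 15 (E)-tributyl(1-ethoxy-5-methylhexa-1,4-dien-1-yl)stannane
Conditions: Bu3SnH, Pd(PPh3)4 (2 mol %), THF, 0 °C → rt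
Reagents that add atoms: tributyltin hydride, CCCC[SnH](CCCC)CCCC
Why: Palladium-catalysed syn-hydrostannation: with heteroatom-substituted alkynes tin goes to the heteroatom-bearing carbon and hydrogen to the β-carbon on the same face, which should give the E α-ethoxyalkenylstannane.

Step 7
Reactants: 15 (E)-tributyl(1-ethoxy-5-methylhexa-1,4-dien-1-yl)stannane, 10 silyloxycyclobutenone (product of step 4)
Product: 20 methyl 2-[3-ethoxy-2-hydroxy-6-methoxy-4,5-bis(3-methylbut-2-enyl)phenoxy]-4,6-bis(triisopropylsilyloxy)benzoate, via alkenyllithium 16 (not isolated), via lithium cyclobutenolate 17 (not isolated), via lithium trienolate 18 (not isolated), via lithium cyclohexadienolate 19 (not isolated)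
Conditions: 15, n-BuLi, THF, −78 °C; 10, −78 °C → rt; then 1 M HCl, 0 °C → rt
Reagents that add atoms: none
Why: n-BuLi converts 15 by tin–lithium exchange with retention into alkenyllithium 16, which adds 1,2 to the strained carbonyl of 10 (future C3) and forms C3–C4. Cyclobutenolate 17 then opens in an oxyanion-accelerated conrotatory 4π process that breaks the C3–C6 σ-bond, the oxido group turning outward and the alkenyl group inward, so that trienolate 18 has the Z central double bond that closure needs. Ring B closes by a disrotatory 6π electrocyclisation that forms C5–C6 (19), and on acidification the tertiary C6–OSiMe3 group ionises to a cation stabilised by the C2 and C4 oxygens, which loses the C5 proton to give phenol 20. The closest known reaction types are the squarate ester cascade (organolithium additions, 4π opening, electrocyclic closure) and the two-carbon ring expansion of cyclobutenones and benzocyclobutenones by alkenyllithium addition, the latter ending in aromatisation by loss of an oxygen leaving group. No stereocentre survives, so the facial selectivity of the addition and the geometry at the C6 terminus are irrelevant. The step needs attack on the cyclobutenone carbonyl rather than on the benzoate, which the two ortho substituents of the ester secure at −78 °C, and the substitution pattern is fixed by connectivity because only one hexatriene can form and only the sp3-bound silyloxy group can leave.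

Step 8
Reactants: 20 phenol (product of step 7)
Product: 21 methyl 2-[3-ethoxy-2,6-dimethoxy-4,5-bis(3-methylbut-2-enyl)phenoxy]-4,6-bis(triisopropylsilyloxy)benzoate
Conditions: MeI, K2CO3, acetone, rt
Reagents that add atoms: iodomethane, CI
Why: Williamson ether synthesis on the only free phenol (C3–OH), which at room temperature should outrun lactonisation of the phenolate onto the hindered benzoate and leave the triisopropylsilyl ethers intact.

Step 9
Reactants: 21 triether (product of step 8)
Product: 22 methyl 2-{[2-methoxy-4,5-bis(3-methylbut-2-enyl)-3,6-dioxocyclohexa-1,4-dien-1-yl]oxy}-4,6-bis(triisopropylsilyloxy)benzoate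
Conditions: (NH4)2Ce(NO3)6, MeCN/H2O, 0 °C
Reagents that add atoms: water, O
Why: Oxidative dealkylation of a 1,4-dialkoxyarene by tetravalent cerium: only C1–OMe and C4–OEt are para-related, so water attacks there and methanol and ethanol leave, while the less electron-rich ring A, the prenyl groups and the silyl ethers should survive the short exposure.

Step 10
Reactants: 22 bis(triisopropylsilyl) ether of the target
Product: 23 atrovirinone
Conditions: HF·pyridine, THF, 0 °C → rt
Reagents that add atoms: none
Why: Fluoride cleavage of aryl silyl ethers under mildly acidic, non-nucleophilic conditions that spare the vinylogous aryl ester, the quinone and the prenyl groups.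

Compound list
1 | methyl 2,4,6-trihydroxybenzoate | COC(=O)c1c(O)cc(O)cc1O | starting material
2 | methyl 2-hydroxy-4,6-bis(triisopropylsilyloxy)benzoate | COC(=O)c1c(O)cc(O[Si](C(C)C)(C(C)C)C(C)C)cc1O[Si](C(C)C)(C(C)C)C(C)C | intermediate
3 | squaric acid | O=C1C(O)=C(O)C1=O | starting material
4 | 3,4-dichlorocyclobut-3-ene-1,2-dione | O=C1C(Cl)=C(Cl)C1=O | intermediate
5 | methyl 2-[(2-chloro-3,4-dioxocyclobut-1-en-1-yl)oxy]-4,6-bis(triisopropylsilyloxy)benzoate | O=C1C(=O)C(Cl)=C1Oc2cc(O[Si](C(C)C)(C(C)C)C(C)C)cc(O[Si](C(C)C)(C(C)C)C(C)C)c2C(=O)OC | intermediate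
6 | methyl 2-[(2-methoxy-3,4-dioxocyclobut-1-en-1-yl)oxy]-4,6-bis(triisopropylsilyloxy)benzoate | O=C1C(=O)C(OC)=C1Oc2cc(O[Si](C(C)C)(C(C)C)C(C)C)cc(O[Si](C(C)C)(C(C)C)C(C)C)c2C(=O)OC | intermediate
7 | 1-chloro-3-methylbut-2-ene | CC(C)=CCCl | starting material
8 | prenylbarium chloride | CC(C)=CC[Ba]Cl | intermediate
9 | chlorobarium alkoxide of the 4-hydroxy-4-prenylcyclobutenone (racemic) | Cl[Ba]OC1(CC=C(C)C)C(=O)C(Oc2cc(O[Si](C(C)C)(C(C)C)C(C)C)cc(O[Si](C(C)C)(C(C)C)C(C)C)c2C(=O)OC)=C1OC | intermediate
10 | (±)-methyl 2-{[2-methoxy-3-(3-methylbut-2-enyl)-4-oxo-3-(trimethylsilyloxy)cyclobut-1-en-1-yl]oxy}-4,6-bis(triisopropylsilyloxy)benzoate | C[Si](C)(C)OC1(CC=C(C)C)C(=O)C(Oc2cc(O[Si](C(C)C)(C(C)C)C(C)C)cc(O[Si](C(C)C)(C(C)C)C(C)C)c2C(=O)OC)=C1OC | intermediate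
11 | ethoxyacetylene | CCOC#C | starting material
12 | 1-bromo-3-methylbut-2-ene | CC(C)=CCBr | starting material
13 | lithium ethoxyacetylide | CCOC#C[Li] | intermediate
14 | 1-ethoxy-5-methylhex-4-en-1-yne | CCOC#CCC=C(C)C | intermediate
15 | (E)-tributyl(1-ethoxy-5-methylhexa-1,4-dien-1-yl)stannane | CCO/C(=C\CC=C(C)C)[Sn](CCCC)(CCCC)CCCC | intermediate
16 | (Z)-(1-ethoxy-5-methylhexa-1,4-dien-1-yl)lithium | CCO/C(=C\CC=C(C)C)[Li] | intermediate
17 | lithium cyclobutenolate, 1,2-adduct of 16 to 10 (diastereomer mixture) | CCO/C(=C\CC=C(C)C)C1(O[Li])C(Oc2cc(O[Si](C(C)C)(C(C)C)C(C)C)cc(O[Si](C(C)C)(C(C)C)C(C)C)c2C(=O)OC)=C(OC)C1(CC=C(C)C)O[Si](C)(C)C | intermediate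
18 | ring-opened lithium trienolate (alkenyl group and C1 cis on the central double bond, C6 terminus undefined) | CCO/C(=C\CC=C(C)C)C(/O[Li])=C(/Oc2cc(O[Si](C(C)C)(C(C)C)C(C)C)cc(O[Si](C(C)C)(C(C)C)C(C)C)c2C(=O)OC)C(OC)=C(CC=C(C)C)O[Si](C)(C)C | intermediate
19 | lithium cyclohexadienolate (diastereomer mixture) | [Li]OC1=C(OCC)C(CC=C(C)C)C(CC=C(C)C)(O[Si](C)(C)C)C(OC)=C1Oc2cc(O[Si](C(C)C)(C(C)C)C(C)C)cc(O[Si](C(C)C)(C(C)C)C(C)C)c2C(=O)OC | intermediate
20 | methyl 2-[3-ethoxy-2-hydroxy-6-methoxy-4,5-bis(3-methylbut-2-enyl)phenoxy]-4,6-bis(triisopropylsilyloxy)benzoate | COC(=O)c1c(Oc2c(O)c(OCC)c(CC=C(C)C)c(CC=C(C)C)c2OC)cc(O[Si](C(C)C)(C(C)C)C(C)C)cc1O[Si](C(C)C)(C(C)C)C(C)C | intermediate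
21 | methyl 2-[3-ethoxy-2,6-dimethoxy-4,5-bis(3-methylbut-2-enyl)phenoxy]-4,6-bis(triisopropylsilyloxy)benzoate | COC(=O)c1c(Oc2c(OC)c(OCC)c(CC=C(C)C)c(CC=C(C)C)c2OC)cc(O[Si](C(C)C)(C(C)C)C(C)C)cc1O[Si](C(C)C)(C(C)C)C(C)C | intermediate
22 | methyl 2-{[2-methoxy-4,5-bis(3-methylbut-2-enyl)-3,6-dioxocyclohexa-1,4-dien-1-yl]oxy}-4,6-bis(triisopropylsilyloxy)benzoate | COC(=O)c1c(OC2=C(OC)C(=O)C(CC=C(C)C)=C(CC=C(C)C)C2=O)cc(O[Si](C(C)C)(C(C)C)C(C)C)cc1O[Si](C(C)C)(C(C)C)C(C)C | intermediate
23 | atrovirinone | COC(=O)c1c(O)cc(O)cc1OC1=C(OC)C(=O)C(CC=C(C)C)=C(CC=C(C)C)C1=O | target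

Total step count: 10 steps. Longest linear sequence: 7 steps (steps 1, 3, 4, 7, 8, 9, 10; the branch through steps 2, 3, 4, 7, 8, 9, 10 is equally long).

Steps most likely to fail

Step 7 (key step).
- **Risk:** Proton transfer from the doubly allylic CH2 to the carbanionic carbon of 16 may occur before it adds. Conjugate addition at C1 may compete with 1,2-addition. The 6π closure onto the fully substituted C6 terminus may be sluggish, so that the open trienolate is only protonated on work-up.
- **Fallback:** It sets out from 6 and comes back at 22, building ring B by a Moore rearrangement instead.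
  - Prenyl bromide 12 and ethynylmagnesium bromide with CuCl give 5-methylhex-4-en-1-yne F1.
  - Its lithium acetylide (n-BuLi, THF, −78 °C) adds to 6 to give the 4-alkynyl-4-hydroxycyclobutenone F2.
  - Heating in toluene opens F2 to the enynylketene, which closes to the monoprenylated quinone F3.
  - BF3·OEt2-promoted allylation of F3 with tributyl(3-methylbut-2-enyl)stannane at −78 °C gives the diprenylated hydroquinone F4.
  - Ag2O oxidises F4 to 22.
  - Both free positions end up prenylated, so the carbonyl of 6 at which the acetylide adds does not matter.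

Step 4.
- **Risk:** Allylic transposition may occur during the carbonyl addition. Addition may go to the carbonyl next to C–OAr. Addition–elimination may expel the aryloxide.
- **Fallback:** It sets out from 6 and comes back at 10. Allylmagnesium bromide, which has no regiochemical ambiguity in the allyl unit, is added at −78 °C and the alkoxide is trapped with Me3SiCl to give the 4-allyl-4-(trimethylsilyloxy)cyclobutenone F5. Cross-metathesis of F5 with 2-methylbut-2-ene and the second-generation Grubbs catalyst (CH2Cl2, 40 °C) turns the allyl group into the prenyl group of 10. At this stage no second alkene is close enough for ring closure.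

Step 6.
- **Risk:** Tin may be delivered to the β-carbon. The acid-sensitive enol ether stannane may protodestannylate during purification.
- **Fallback:** It sets out from 12 and comes back at 15 without any alkyne.
  - The lithium enolate of ethyl acetate (LiN(i-Pr)2, THF, −78 °C) is alkylated with 12 to give ethyl 5-methylhex-4-enoate F6.
  - Kinetic enolisation of F6 with LiN(i-Pr)2 in THF and trapping with (PhO)2P(O)Cl gives the ketene acetal phosphate F7, with the side chain cis to OEt.
  - Stannylation with Bu3SnSnBu3, LiCl and Pd(PPh3)4 replaces the phosphate with retention and gives 15.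

Further compounds
F1 | step 7 | 5-methylhex-4-en-1-yne | C#CCC=C(C)C
F2 | step 7 | (±)-methyl 2-{[3-hydroxy-2-methoxy-3-(5-methylhex-4-en-1-ynyl)-4-oxocyclobut-1-en-1-yl]oxy}-4,6-bis(triisopropylsilyloxy)benzoate | O=C1C(Oc2cc(O[Si](C(C)C)(C(C)C)C(C)C)cc(O[Si](C(C)C)(C(C)C)C(C)C)c2C(=O)OC)=C(OC)C1(O)C#CCC=C(C)C
F3 | step 7 | 2-aryloxy-3-methoxy-6-(3-methylbut-2-enyl)-1,4-benzoquinone (aryl = ring A of 22) | O=C1C(Oc2cc(O[Si](C(C)C)(C(C)C)C(C)C)cc(O[Si](C(C)C)(C(C)C)C(C)C)c2C(=O)OC)=C(OC)C(=O)C=C1CC=C(C)C
F4 | step 7 | 2-aryloxy-3-methoxy-5,6-bis(3-methylbut-2-enyl)benzene-1,4-diol (aryl = ring A of 22) | Oc1c(Oc2cc(O[Si](C(C)C)(C(C)C)C(C)C)cc(O[Si](C(C)C)(C(C)C)C(C)C)c2C(=O)OC)c(OC)c(O)c(CC=C(C)C)c1CC=C(C)C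
F5 | step 4 | (±)-methyl 2-{[3-allyl-2-methoxy-4-oxo-3-(trimethylsilyloxy)cyclobut-1-en-1-yl]oxy}-4,6-bis(triisopropylsilyloxy)benzoate | C[Si](C)(C)OC1(CC=C)C(=O)C(Oc2cc(O[Si](C(C)C)(C(C)C)C(C)C)cc(O[Si](C(C)C)(C(C)C)C(C)C)c2C(=O)OC)=C1OC
F6 | step 6 | ethyl 5-methylhex-4-enoate | CCOC(=O)CCC=C(C)C
F7 | step 6 | (E)-1-ethoxy-5-methylhexa-1,4-dien-1-yl diphenyl phosphate | CCO/C(=C\CC=C(C)C)OP(=O)(Oc1ccccc1)Oc1ccccc1
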